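**Plan**

1. Numbering: chain C1 (lactone C=O) to C9 (CH3 on C8), with methyls on C2, C4 and C6. Ring A is the tetrahydropyran (O, C4, C5, C6, C7, C8). Ring B is the δ-lactone (C1–C5, O). The rings are trans-fused at C4–C5.
2. Enabling feature: in ring A the ring oxygen on C8 and the ester oxygen on the adjacent C7 are vicinal and antiperiplanar (C8-CH3 and C7-O-acyl both equatorial, 2,3-trans). This is the retron of a 1,2-shift of the ring oxygen from C7 to C8 through a bicyclic oxiranium ion.
3. Cuts: first C7–O(acyl) together with C8–O(ring), which gives (Z)-4-oxodec-2-enoic acid and a tetrahydrofuran (O, C4–C7) bearing a C8 sulfonate. Then C2–C3 and C1–O(C5) (ring B, from a propionate), C4–O (epoxide opening), C4=C5 (Wittig) and C6–C7 (crotylboration), back to methyl (R)-lactate (C8, C9).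
4. Forward order: chain C9→C3, then the tetrahydrofuran, then ring B. Ring A arises last, by one-atom expansion of the tetrahydrofuran in the same event that joins the side chain.
5. Stereochemistry: C8 comes from (R)-lactate and C7/C6 from Brown crotylboration; C8 and C7 are both inverted in the key step. C4/C5 come from Sharpless epoxidation plus invertive opening. C2/C3 come from syn-hydrogenation opposite the C4 methyl. The Z-alkene comes from the ring of 2-hexylfuran.

Key step: step 17

Remark: acid 23 is drawn open-chain; the free acid rests largely as 5-hexyl-5-hydroxyfuran-2(5H)-one, whereas its salts are open-chain carboxylates. TBS = tert-butyldimethylsilyl, Ipc = isopinocampheyl.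

**Step 1**
Reactants: 1 methyl (R)-lactate
Product: 2 methyl (2R)-2-(TBS-oxy)propanoate
Conditions: TBSCl, imidazole, DMF, rt
Reagents that add atoms: tert-butyldimethylsilyl chloride, CC(C)(C)[Si](C)(C)Cl
Why: Imidazole-promoted silyl ether formation on a secondary alcohol, which does not touch the lactate stereocentre (future C8).

**Step 2**
Reactants: 2 methyl (2R)-2-(TBS-oxy)propanoate
Product: 3 (2R)-2-(TBS-oxy)propanal
Conditions: i-Bu2AlH (1.05 equiv), CH2Cl2, −78 °C; aq. Rochelle salt
Reagents that add atoms: none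
Why: Partial ester reduction stops at the tetrahedral aluminate at low temperature, so the configurationally labile α-silyloxy aldehyde is released only on work-up and is used at once.

**Step 3**
Reactants: 3 (2R)-2-(TBS-oxy)propanal
Product: 5 (2R,3S,4S)-2-(TBS-oxy)-4-methylhex-5-en-3-ol, via diisopinocampheylborinate ester 4 (not isolated)
Conditions: trans-2-butene, n-BuLi, KOt-Bu, THF, −78 to −45 °C; (−)-Ipc2BOMe, −78 °C; BF3·OEt2; 3, −78 °C; then NaOH, H2O2, 0 °C to rt
Reagents that add atoms: trans-2-butene, C/C=C/C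
Why: Brown (E)-crotylboration, in which the chair Zimmerman–Traxler transition state turns the E geometry into the anti C6-methyl/C7-hydroxyl relationship and the Ipc ligands derived from (+)-α-pinene direct attack to the Si face of 3, which is also the Felkin–Anh face (C7–O anti to C8–O), so the case is matched.

**Step 4**
Reactants: 5 (2R,3S,4S)-2-(TBS-oxy)-4-methylhex-5-en-3-ol
Product: 7 ethyl (2E,4S,5S,6R)-6-(TBS-oxy)-5-hydroxy-2,4-dimethylhept-2-enoate, via β-hydroxy aldehyde 6 (not isolated)
Conditions: O3, CH2Cl2, −78 °C; PPh3; then Ph3P=C(CH3)CO2Et (excess), −78 °C to rt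
Reagents that add atoms: ozone, [O-][O+]=O (oxygen of 6 only); ethyl 2-(triphenylphosphoranylidene)propanoate, CCOC(=O)C(C)=P(c1ccccc1)(c1ccccc1)c1ccccc1
Why: Ozonolysis followed in the same flask by a Wittig olefination with a stabilised α-branched ylide, which is E-selective and mild enough neither to epimerise C6 nor to dehydrate the β-hydroxy aldehyde.

**Step 5**
Reactants: 7 ethyl (2E,4S,5S,6R)-6-(TBS-oxy)-5-hydroxy-2,4-dimethylhept-2-enoate
Product: 8 (2E,4S,5S,6R)-6-(TBS-oxy)-2,4-dimethylhept-2-ene-1,5-diol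
Conditions: i-Bu2AlH (3.5 equiv), CH2Cl2, −78 °C; aq. Rochelle salt
Reagents that add atoms: none
Why: 1,2-Reduction of an enoate to the allylic alcohol, which leaves alkene geometry, silyl ether and stereocentres unchanged.

**Step 6**
Reactants: 8 (2E,4S,5S,6R)-6-(TBS-oxy)-2,4-dimethylhept-2-ene-1,5-diol
Product: 10 (2R,3S,4S,5S)-5-[(1R)-1-(TBS-oxy)ethyl]-2-(hydroxymethyl)-2,4-dimethyloxolan-3-ol, via epoxy diol 9 (not isolated)
Conditions: Ti(OiPr)4 (cat.), L-(+)-diethyl tartrate (cat.), t-BuOOH, 4 Å MS, CH2Cl2, −20 °C; crude 9, camphorsulfonic acid (cat.), CH2Cl2, 0 °C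
Reagents that add atoms: tert-butyl hydroperoxide, CC(C)(C)OO
Why: Sharpless asymmetric epoxidation with the L-(+)-tartrate gives the (2S,3S)-epoxy alcohol (C4, C5) under reagent control, and acid then lets the C7 hydroxyl open it in the 5-endo-tet mode at the tertiary C4 with inversion (the 4-exo path to an oxetane is not competitive), which sets C4 and C5 and gives the all-trans tetrahydrofuran.

**Step 7**
Reactants: 10 (2R,3S,4S,5S)-5-[(1R)-1-(TBS-oxy)ethyl]-2-(hydroxymethyl)-2,4-dimethyloxolan-3-ol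
Product: 11 (2S,3S,4S,5S)-5-[(1R)-1-(TBS-oxy)ethyl]-3-hydroxy-2,4-dimethyloxolane-2-carboxylic acid
Conditions: TEMPO (cat.), PhI(OAc)2 (2.2 equiv), MeCN–H2O, rt
Reagents that add atoms: water, O
Why: Oxoammonium oxidation takes the unhindered primary alcohol through the aldehyde hydrate to the acid, while the C5 hydroxyl, flanked by quaternary C4 and branched C6, reacts far more slowly and C4 has no hydrogen to epimerise.

**Step 8**
Reactants: 11 (2S,3S,4S,5S)-5-[(1R)-1-(TBS-oxy)ethyl]-3-hydroxy-2,4-dimethyloxolane-2-carboxylic acid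
Product: 12 methyl ester of 11
Conditions: MeI, K2CO3, DMF, rt
Reagents that add atoms: iodomethane, CI
Why: Carboxylate O-alkylation (SN2) esterifies the hindered α-quaternary acid without carbonyl activation and leaves the free hydroxyl alone.

**Step 9**
Reactants: 12 methyl ester of 11
Product: 13 methyl (2S,3S,4R,5S)-5-[(1R)-1-(TBS-oxy)ethyl]-2,4-dimethyl-3-(propanoyloxy)oxolane-2-carboxylate
Conditions: (EtCO)2O, Et3N, DMAP (cat.), CH2Cl2, rt
Reagents that add atoms: propionic anhydride, CCC(=O)OC(=O)CC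
Why: DMAP-catalysed acylation of the only free hydroxyl brings in C1, C2 and the C2 methyl as a propionate.

**Step 10**
Reactants: 13 methyl (2S,3S,4R,5S)-5-[(1R)-1-(TBS-oxy)ethyl]-2,4-dimethyl-3-(propanoyloxy)oxolane-2-carboxylate
Product: 14 (1S,6S,8S,9R)-8-[(1R)-1-(TBS-oxy)ethyl]-5-hydroxy-4,6,9-trimethyl-2,7-dioxabicyclo[4.3.0]non-4-en-3-one (enol form of the β-keto lactone)
Conditions: LiN(SiMe3)2 (2.5 equiv), THF, −78 to 0 °C; cold 1 M HCl
Reagents that add atoms: none
Why: Dieckmann-type intramolecular Claisen condensation (6-exo-trig) in which only the propionate can be enolised because the methyl ester sits on quaternary C4, so β-elimination and epimerisation cannot compete and formation of the stabilised β-dicarbonyl enolate drives closure of ring B in the trans-fused form dictated by C4 and C5.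

**Step 11**
Reactants: 14 enol lactone
Product: 15 (1S,4R,5S,6R,8S,9R)-8-[(1R)-1-(TBS-oxy)ethyl]-5-hydroxy-4,6,9-trimethyl-2,7-dioxabicyclo[4.3.0]nonan-3-one
Conditions: H2 (50 bar), Raney Ni, EtOAc, rt
Reagents that add atoms: none
Why: Heterogeneous syn-hydrogenation of a 4-hydroxy-5,6-dihydropyran-2-one, a reaction type known to give cis-3-alkyl-4-hydroxy-δ-lactones, should deliver both hydrogens to the face opposite the pseudo-axial C4 methyl and the C5–C6 bond, which sets C3 (S) and C2 (R) with hydroxyl and methyl cis to that methyl.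

**Step 12**
Reactants: 15 hydroxy lactone
Product: 16 (1S,4R,5S,6S,8S,9R)-8-[(1R)-1-(TBS-oxy)ethyl]-4,6,9-trimethyl-3-oxo-2,7-dioxabicyclo[4.3.0]nonan-5-yl acetate
Conditions: Ac2O, pyridine, DMAP (cat.), CH2Cl2, 0 °C to rt
Reagents that add atoms: acetic anhydride, CC(=O)OC(C)=O
Why: Standard acetylation of the remaining secondary alcohol under conditions too weakly basic to epimerise C2 or to eliminate the β-acyloxy group.

**Step 13**
Reactants: 16 acetate
Product: 17 (1S,4R,5S,6S,8S,9R)-8-[(1R)-1-hydroxyethyl]-4,6,9-trimethyl-3-oxo-2,7-dioxabicyclo[4.3.0]nonan-5-yl acetate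
Conditions: HF·pyridine, THF, 0 °C to rt
Reagents that add atoms: none
Why: Fluoride cleavage of the silyl ether in a buffered acidic medium spares lactone, acetate and the base-sensitive C2 centre.

**Step 14**
Reactants: 17 C8 alcohol
Product: 18 C8 chloromethanesulfonate of 17 (8R)
Conditions: ClCH2SO2Cl, 2,6-lutidine, CH2Cl2, 0 °C
Reagents that add atoms: chloromethanesulfonyl chloride, ClCS(=O)(=O)Cl
Why: Sulfonylation of the only free hydroxyl proceeds with retention at C8 and installs a leaving group well above a mesylate in reactivity yet stable to isolation.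

**Step 15**
Reactants: 19 furan; 20 1-bromohexane
Product: 22 2-hexylfuran, via 2-furyllithium 21 (not isolated)
Conditions: n-BuLi, THF, 0 °C; then 20, 0 °C to rt
Reagents that add atoms: none
Why: α-Lithiation of furan followed by SN2 alkylation with a primary bromide.

**Step 16**
Reactants: 22 2-hexylfuran
Product: 23 (2Z)-4-oxodec-2-enoic acid
Conditions: NaClO2, NaH2PO4, t-BuOH–H2O, rt
Reagents that add atoms: sodium chlorite, [Na+].[O-]Cl=O
Why: Oxidative ring opening of a 2-alkylfuran with chlorite gives the 4-oxo-2-enoic acid, whose Z geometry is inherited from the furan ring and held by the cyclic lactol tautomer.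

**Step 17**
Reactants: 18 C8 chloromethanesulfonate; 23 (2Z)-4-oxodec-2-enoic acid
Product: 26 botcinin J, via zinc carboxylate 24 (not isolated), via bicyclic oxiranium ion 25 (not isolated)
Conditions: 23 (3 equiv), ZnEt2 (1.5 equiv), 1,4-dioxane, 0 °C to rt; then 18, 4 Å MS, 50 °C, dark
Reagents that add atoms: none
Why: Proposed new method: ZnEt2 turns 23 into the open-chain zinc carboxylate 24, whose Lewis-acidic zinc assists departure of the chloromethanesulfonate while the tetrahydrofuran oxygen displaces it from the rear (3-exo-tet, inversion at C8) to give the trans-disubstituted 1-oxoniabicyclo[3.1.0]hexane 25. The carboxylate then cleaves the shared C7–O bond by SN2 attack at C7 (inversion), so the five-membered ring becomes ring A by a one-atom expansion and the C7–O ester bond to the side chain forms in the same event. The closest known reaction type is the stereospecific rearrangement–ring expansion of 2-(1-sulfonyloxyalkyl)tetrahydrofurans, including ones trans-fused to a six-membered ether, to 2,3-trans-3-acyloxy- or 3-hydroxytetrahydropyrans with Zn(OAc)2 in aqueous acetic acid or dioxane; what is new is that a stoichiometric, functionalised carboxylate in an anhydrous medium replaces solvent acetate or water. Both new stereocentres follow from the double inversion, the (8R)-sulfonate giving the (8S)-ether and the (7S)-ether giving the (7R)-ester, each substituent ending equatorial. The step needs attack at C7 rather than C8, participation rather than direct SN2 at C8, O-alkylation of the carboxylate rather than of the lactol tautomer, and retention of the Z-alkene. These are secured in turn by release of the strain of the trans-fused five/six system into an all-equatorial trans-fused six/six system, by a weakly nucleophilic zinc-bound carboxylate in a poorly dissociating solvent combined with a very good leaving group, by the preformed salt (open form only), and by the absence of amines, phosphines, halide and light.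

**Compound list**

1 | methyl (R)-lactate | C[C@@H](O)C(=O)OC | starting material
2 | methyl (2R)-2-(TBS-oxy)propanoate | C[C@@H](O[Si](C)(C)C(C)(C)C)C(=O)OC | intermediate
3 | (2R)-2-(TBS-oxy)propanal | C[C@@H](O[Si](C)(C)C(C)(C)C)C=O | intermediate
4 | diisopinocampheylborinate ester of 5 | C[C@@H](O[Si](C)(C)C(C)(C)C)[C@@H](OB([C@@H]1C[C@@H]2C[C@H]([C@H]1C)C2(C)C)[C@@H]1C[C@@H]2C[C@H]([C@H]1C)C2(C)C)[C@@H](C)C=C | intermediate
5 | (2R,3S,4S)-2-(TBS-oxy)-4-methylhex-5-en-3-ol | C[C@@H](O[Si](C)(C)C(C)(C)C)[C@@H](O)[C@@H](C)C=C | intermediate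
6 | (2R,3S,4R)-4-(TBS-oxy)-3-hydroxy-2-methylpentanal | C[C@@H](O[Si](C)(C)C(C)(C)C)[C@@H](O)[C@@H](C)C=O | intermediate
7 | ethyl (2E,4S,5S,6R)-6-(TBS-oxy)-5-hydroxy-2,4-dimethylhept-2-enoate | C[C@@H](O[Si](C)(C)C(C)(C)C)[C@@H](O)[C@@H](C)/C=C(\C)C(=O)OCC | intermediate
8 | (2E,4S,5S,6R)-6-(TBS-oxy)-2,4-dimethylhept-2-ene-1,5-diol | C[C@@H](O[Si](C)(C)C(C)(C)C)[C@@H](O)[C@@H](C)/C=C(\C)CO | intermediate
9 | {(2S,3S)-3-[(2R,3S,4R)-4-(TBS-oxy)-3-hydroxypentan-2-yl]-2-methyloxiran-2-yl}methanol | C[C@@H](O[Si](C)(C)C(C)(C)C)[C@@H](O)[C@@H](C)[C@@H]1O[C@@]1(C)CO | intermediate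
10 | (2R,3S,4S,5S)-5-[(1R)-1-(TBS-oxy)ethyl]-2-(hydroxymethyl)-2,4-dimethyloxolan-3-ol | C[C@@H](O[Si](C)(C)C(C)(C)C)[C@H]1O[C@](C)(CO)[C@@H](O)[C@@H]1C | intermediate
11 | (2S,3S,4S,5S)-5-[(1R)-1-(TBS-oxy)ethyl]-3-hydroxy-2,4-dimethyloxolane-2-carboxylic acid | C[C@@H](O[Si](C)(C)C(C)(C)C)[C@H]1O[C@](C)(C(=O)O)[C@@H](O)[C@@H]1C | intermediate
12 | methyl ester of 11 | C[C@@H](O[Si](C)(C)C(C)(C)C)[C@H]1O[C@](C)(C(=O)OC)[C@@H](O)[C@@H]1C | intermediate
13 | methyl (2S,3S,4R,5S)-5-[(1R)-1-(TBS-oxy)ethyl]-2,4-dimethyl-3-(propanoyloxy)oxolane-2-carboxylate | C[C@@H](O[Si](C)(C)C(C)(C)C)[C@H]1O[C@](C)(C(=O)OC)[C@@H](OC(=O)CC)[C@@H]1C | intermediate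
14 | (1S,6S,8S,9R)-8-[(1R)-1-(TBS-oxy)ethyl]-5-hydroxy-4,6,9-trimethyl-2,7-dioxabicyclo[4.3.0]non-4-en-3-one | C[C@@H](O[Si](C)(C)C(C)(C)C)[C@H]1O[C@]2(C)C(O)=C(C)C(=O)O[C@H]2[C@@H]1C | intermediate
15 | (1S,4R,5S,6R,8S,9R)-8-[(1R)-1-(TBS-oxy)ethyl]-5-hydroxy-4,6,9-trimethyl-2,7-dioxabicyclo[4.3.0]nonan-3-one | C[C@@H](O[Si](C)(C)C(C)(C)C)[C@H]1O[C@]2(C)[C@@H](O)[C@@H](C)C(=O)O[C@H]2[C@@H]1C | intermediate
16 | (1S,4R,5S,6S,8S,9R)-8-[(1R)-1-(TBS-oxy)ethyl]-4,6,9-trimethyl-3-oxo-2,7-dioxabicyclo[4.3.0]nonan-5-yl acetate | C[C@@H](O[Si](C)(C)C(C)(C)C)[C@H]1O[C@]2(C)[C@@H](OC(C)=O)[C@@H](C)C(=O)O[C@H]2[C@@H]1C | intermediate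
17 | (1S,4R,5S,6S,8S,9R)-8-[(1R)-1-hydroxyethyl]-4,6,9-trimethyl-3-oxo-2,7-dioxabicyclo[4.3.0]nonan-5-yl acetate | C[C@@H](O)[C@H]1O[C@]2(C)[C@@H](OC(C)=O)[C@@H](C)C(=O)O[C@H]2[C@@H]1C | intermediate
18 | chloromethanesulfonate of 17 at the (1R)-1-hydroxyethyl group (C8) | C[C@@H](OS(=O)(=O)CCl)[C@H]1O[C@]2(C)[C@@H](OC(C)=O)[C@@H](C)C(=O)O[C@H]2[C@@H]1C | intermediate
19 | furan | c1ccoc1 | starting material
20 | 1-bromohexane | CCCCCCBr | starting material
21 | 2-furyllithium | [Li]c1ccco1 | intermediate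
22 | 2-hexylfuran | CCCCCCc1ccco1 | intermediate
23 | (2Z)-4-oxodec-2-enoic acid | CCCCCCC(=O)/C=C\C(=O)O | intermediate
24 | zinc bis[(2Z)-4-oxodec-2-enoate] | CCCCCCC(=O)/C=C\C(=O)[O-].CCCCCCC(=O)/C=C\C(=O)[O-].[Zn+2] | intermediate
25 | oxiranium ion (O bonded to C4, C7 and C8; C6 and C9 trans on the three-membered ring), chloromethanesulfonate salt | C[C@@H]1[O+]2[C@H]1[C@@H](C)[C@@H]3OC(=O)[C@H](C)[C@H](OC(C)=O)[C@@]23C.[O-]S(=O)(=O)CCl | intermediate
26 | botcinin J, (1S,4R,5S,6S,8S,9R,10R)-5-acetoxy-4,6,8,10-tetramethyl-3-oxo-2,7-dioxabicyclo[4.4.0]decan-9-yl (2Z)-4-oxodec-2-enoate | CCCCCCC(=O)/C=C\C(=O)O[C@@H]1[C@@H](C)[C@@H]2OC(=O)[C@H](C)[C@H](OC(C)=O)[C@@]2(C)O[C@H]1C | target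

**Step count**

Total step count: 17. Longest linear sequence: 15 (steps 1–14 and 17).

**Steps most likely to fail**

Step 17. The oxiranium ion may be captured at C8, or the sulfonate may be displaced directly, so that no expansion occurs. Ionisation may be slow because two β-acyloxy groups lower the nucleophilicity of the ring oxygen. The alkene may drift from Z to E.
The fallback sets out from 18 and 23 and returns at 26. The known solvolytic form of the ring expansion (Zn(OAc)2, dioxane–H2O, 50 °C), with water as the nucleophile, gives the ring A alcohol 9-hydroxy-4,6,8,10-tetramethyl-3-oxo-2,7-dioxabicyclo[4.4.0]decan-5-yl acetate F1. Separately, 23 is isomerised with catalytic pyridine to (2E)-4-oxodec-2-enoic acid F2, which has no ring tautomer. Yamaguchi esterification (2,4,6-trichlorobenzoyl chloride, Et3N; then F1, DMAP, toluene) gives the (2E)-isomer of botcinin J F3. Irradiation (350 nm, benzene) sets up the E/Z photoequilibrium of the ene-dicarbonyl unit. 26 is separated from this mixture and F3 is recycled.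

Step 11. Hydrogen uptake may be sluggish at a tetrasubstituted enol next to quaternary C4. Reduction may also run through the keto tautomer, with loss of control at C2.
The fallback sets out from 10 and returns at 15, bypassing steps 7–11. TEMPO/PhI(OAc)2 in dry CH2Cl2 stops at the hydroxy aldehyde 5-[(1R)-1-(TBS-oxy)ethyl]-3-hydroxy-2,4-dimethyloxolane-2-carbaldehyde F4. A second Brown (E)-crotylboration with the reagent from (−)-Ipc2BOMe (Si face of the C3 aldehyde, reagent control) gives the anti adduct with a (1S,2S)-1-hydroxy-2-methylbut-3-enyl group on C4 F5. Ozonolysis (O3; Me2S) gives the six-membered C1 lactol F6. Ag2CO3 on Celite (toluene, reflux) then oxidises the lactol selectively to 15.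

Step 10. Closure of the enolate on the neopentyl-type ester may be slower than fragmentation of the ester enolate, and the flattened trans-fused product is strained.
The fallback sets out from 11 and returns at 14. Acid 11 is activated with 1,1'-carbonyldiimidazole and C-acylates Mg(O2CCH(CH3)CO2Et)2 (Masamune–Brooks reaction) to give the β-keto ester ethyl 2-methyl-3-oxo-3-(oxolan-2-yl)propanoate F7. The C2–C3 bond is thus made intermolecularly on a more reactive acyl donor. p-TsOH in toluene with heating then closes ring B through the C1–O bond to give 14.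

**Further compounds**

F1 | step 17 | (1S,4R,5S,6S,8S,9R,10R)-9-hydroxy-4,6,8,10-tetramethyl-3-oxo-2,7-dioxabicyclo[4.4.0]decan-5-yl acetate | O[C@@H]1[C@@H](C)[C@@H]2OC(=O)[C@H](C)[C@H](OC(C)=O)[C@@]2(C)O[C@H]1C
F2 | step 17 | (2E)-4-oxodec-2-enoic acid | CCCCCCC(=O)/C=C/C(=O)O
F3 | step 17 | (2E)-isomer of botcinin J | CCCCCCC(=O)/C=C/C(=O)O[C@@H]1[C@@H](C)[C@@H]2OC(=O)[C@H](C)[C@H](OC(C)=O)[C@@]2(C)O[C@H]1C
F4 | step 11 | (2S,3S,4S,5S)-5-[(1R)-1-(TBS-oxy)ethyl]-3-hydroxy-2,4-dimethyloxolane-2-carbaldehyde | C[C@@H](O[Si](C)(C)C(C)(C)C)[C@H]1O[C@](C)(C=O)[C@@H](O)[C@@H]1C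
F5 | step 11 | 5-[(1R)-1-(TBS-oxy)ethyl]-2-[(1S,2S)-1-hydroxy-2-methylbut-3-en-1-yl]-2,4-dimethyloxolan-3-ol, ring centres as in 10 | C[C@@H](O[Si](C)(C)C(C)(C)C)[C@H]1O[C@](C)([C@@H](O)[C@@H](C)C=C)[C@@H](O)[C@@H]1C
F6 | step 11 | C1 lactol of 15 (anomers) | C[C@@H](O[Si](C)(C)C(C)(C)C)[C@H]1O[C@]2(C)[C@@H](O)[C@@H](C)C(O)O[C@H]2[C@@H]1C
F7 | step 10 | ethyl 3-{(2S,3S,4S,5S)-5-[(1R)-1-(TBS-oxy)ethyl]-3-hydroxy-2,4-dimethyloxolan-2-yl}-2-methyl-3-oxopropanoate (C2 epimers) | C[C@@H](O[Si](C)(C)C(C)(C)C)[C@H]1O[C@](C)(C(=O)C(C)C(=O)OCC)[C@@H](O)[C@@H]1C
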